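**Retrosynthetic overview**

1. The C40 chain is cut by Wittig disconnections at C11'=C12' (C25 phosphonium salt + C15 hydroxy-aldehyde) and C11=C12 (C15 phosphonium salt + C10 trienedial). Both C15 ends come from one (S)-C15 dienenitrile (HWE at C7=C8 of (S)-α-cyclocitral); the 3-OH of the right ring comes from allylic oxidation and hydride reduction.
2. The (6S) centre and the C4=C5 bond of both rings come from 2,4,4-trimethylcyclohex-2-en-1-one: CBS reduction to the (R)-allylic alcohol, then a suprafacial [2,3]-Wittig–Still shift that trades the C4–O bond for the C6–C7 bond.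
3. Key step: Rh-catalysed insertion of ethene into 2,4,4-trimethylcyclobut-2-en-1-one forms C4–C3 and C2–C1 and the only six-membered carbocycle of the route, which becomes both rings of the target. The C4 carbonyl is a temporary oxidation level that the [2,3] shift removes.
4. Enabling feature: the four-membered ring of the cyclobutenone. Its C1(=O)–C4(CH3)2 σ-bond is strained and allylic to C2=C3, so a low-valent metal can open it to an η3-allyl acyl (vinylketene) unit whose termini are the acyl carbon and the CMe2 carbon.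
5. Ring order: cyclobutenone (ketene + ynol ether [2+2]) → cyclohexenone (key [4+2]) → carried into the left ring and, after C3 oxygenation, the right ring.

Key step: step 3

Remark: the ynol ether, the stannane, the C5 cyanophosphonate and the C10 trienedial used below are taken as catalogue compounds, and positions are quoted in carotenoid numbering (ring C1–C6, chain from C7).

**Route**

Step 1
Reactants: 1 2-methylpropanoyl chloride; 2 1-ethoxyprop-1-yne
Product: 4 3-ethoxy-2,4,4-trimethylcyclobut-2-en-1-one, via dimethylketene 3 (not isolated)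
Conditions: Et3N, Et2O, reflux
Reagents that add atoms: none
Why: Dehydrochlorination of 1 gives dimethylketene, whose electrophilic carbonyl carbon should bond to the nucleophilic methyl-bearing carbon of the ynol ether in a thermal ketene–alkyne [2+2] cycloaddition, which fixes the 3-ethoxy-2-methyl pattern.

Step 2
Reactants: 4 3-ethoxy-2,4,4-trimethylcyclobut-2-en-1-one
Product: 6 2,4,4-trimethylcyclobut-2-en-1-one, via cyclobutenol 5 (not isolated)
Conditions: LiAlH4, Et2O, 0 °C; then 1 M aq HCl, 0 °C to rt
Reagents that add atoms: water, O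
Why: 1,2-Reduction of the vinylogous ester and acid hydrolysis of the ethoxy-allylic alcohol with loss of water and ethanol (Stork–Danheiser-type carbonyl transposition) should give the cyclobutenone, the transposed enone having the same 2,4,4-trimethyl pattern in a four-membered ring.

Step 3
Reactants: 6 2,4,4-trimethylcyclobut-2-en-1-one; 7 ethene
Product: 8 2,4,4-trimethylcyclohex-2-en-1-one
Conditions: [Rh(CO)2Cl]2 (5 mol %), P(C6F5)3 (12 mol %), ethene (20 bar), toluene, 80 °C
Reagents that add atoms: none
Why: Proposed new method: Rh(I) should insert into the strained acyl–C(sp3) bond C1–C4 of 6 (equivalently, bind the vinylketene of 4π ring opening as an η4 complex), ethene then inserts into the Rh–acyl bond, and C(sp3)–C(sp3) reductive elimination at the CMe2 terminus of the η3-allyl alkyl rhodium species releases 8, so that the bonds C1(=O)–C6H2 and C5H2–C4(CH3)2 of 8 (carotenoid C4–C3 and C2–C1) form in one catalytic turnover. The closest known reaction types are the Rh- and Ni-catalysed [4+2] couplings of cyclobutenones and benzocyclobutenones with alkynes and with activated or tethered alkenes by C–C cleavage, and the Rh-catalysed insertion of ethene into ketone C–C bonds. The six-membered ring closes as a formal [4+2] (σ2+π2) annulation by reductive elimination from a seven-membered rhodacycle, and no stereocentre is formed. The step needs cleavage of the acyl–CMe2 bond and not the acyl–vinyl bond, which the substrate secures because only the former is allylic and leads to the η3-allyl acyl unit. It also needs six- over four-ring reductive elimination, which formation of the conjugated, strain-free enone should favour. Decarbonylation, β-hydride elimination and vinylketene dimerisation are to be held back by the π-acidic phosphine, the CO-bearing precatalyst and the ethene pressure.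

Step 4
Reactants: 8 2,4,4-trimethylcyclohex-2-en-1-one
Product: 9 (1R)-2,4,4-trimethylcyclohex-2-en-1-ol
Conditions: (S)-2-methyl-CBS-oxazaborolidine (10 mol %), catecholborane, toluene, −78 °C; then H2O
Reagents that add atoms: none
Why: Corey–Bakshi–Shibata reduction in which the α-methylated alkene arm acts as the large group, so the (S)-catalyst should deliver hydride to the face that gives the (1R)-alcohol.

Step 5
Reactants: 9 (1R)-2,4,4-trimethylcyclohex-2-en-1-ol; 10 tributyl(iodomethyl)stannane
Product: 11 tributyl({[(1R)-2,4,4-trimethylcyclohex-2-en-1-yl]oxy}methyl)stannane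
Conditions: KH, THF, 0 °C; then 10, rt
Reagents that add atoms: none
Why: Williamson etherification of the potassium alkoxide with the primary iodide, the usual entry to stannylmethyl ethers, leaves the carbinol stereocentre untouched.

Step 6
Reactants: 11 tributyl({[(1R)-2,4,4-trimethylcyclohex-2-en-1-yl]oxy}methyl)stannane
Product: 13 [(1S)-2,6,6-trimethylcyclohex-2-en-1-yl]methanol, via alkoxymethyllithium 12 (not isolated)
Conditions: n-BuLi, THF, −78 to −20 °C; then H2O
Reagents that add atoms: none
Why: Tin–lithium exchange gives the α-alkoxymethyllithium, which should undergo the [2,3]-Wittig–Still rearrangement through a five-membered envelope transition state; the C6–C7 bond forms on the ring face that carried the C4–O bond, so (1R) in 11 becomes (1S) in 13 and the double bond moves to C4=C5.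

Step 7
Reactants: 13 [(1S)-2,6,6-trimethylcyclohex-2-en-1-yl]methanol
Product: 14 (1S)-2,6,6-trimethylcyclohex-2-ene-1-carbaldehyde
Conditions: Dess–Martin periodinane, CH2Cl2, 0 °C to rt
Reagents that add atoms: none
Why: Dess–Martin oxidation under near-neutral conditions should give the β,γ-unsaturated aldehyde without epimerisation at C6 or conjugation of the double bond.

Step 8
Reactants: 14 (1S)-2,6,6-trimethylcyclohex-2-ene-1-carbaldehyde; 15 diethyl [(2E)-3-cyano-2-methylprop-2-en-1-yl]phosphonate
Product: 17 (2E,4E)-3-methyl-5-[(1S)-2,6,6-trimethylcyclohex-2-en-1-yl]penta-2,4-dienenitrile, via lithiated phosphonate 16 (not isolated)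
Conditions: LiHMDS, THF, −78 °C; then 14, −78 to 0 °C; chromatographic removal of the minor 2Z isomer
Reagents that add atoms: none
Why: Horner–Wadsworth–Emmons olefination with the preformed, weakly basic phosphonate anion at low temperature should add to the hindered aldehyde faster than it enolises it; the E-selective elimination sets C7=C8 and C9=C10 comes from the reagent.

Step 9
Reactants: 17 (2E,4E)-3-methyl-5-[(1S)-2,6,6-trimethylcyclohex-2-en-1-yl]penta-2,4-dienenitrile
Product: 19 (2E,4E)-3-methyl-5-[(1S)-2,6,6-trimethylcyclohex-2-en-1-yl]penta-2,4-dienal, via N-aluminoaldimine 18 (not isolated)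
Conditions: DIBAL-H, CH2Cl2, −78 °C; then aq Rochelle salt
Reagents that add atoms: water, O
Why: DIBAL-H reduction of a nitrile stops at the N-aluminoaldimine, which hydrolysis converts into the aldehyde.

Step 10
Reactants: 19 (2E,4E)-3-methyl-5-[(1S)-2,6,6-trimethylcyclohex-2-en-1-yl]penta-2,4-dienal
Product: 20 (2E,4E)-3-methyl-5-[(1S)-2,6,6-trimethylcyclohex-2-en-1-yl]penta-2,4-dien-1-ol
Conditions: NaBH4, MeOH, 0 °C
Reagents that add atoms: none
Why: Borohydride 1,2-reduction of the dienal gives the primary allylic alcohol and leaves the alkenes alone.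

Step 11
Reactants: 20 (2E,4E)-3-methyl-5-[(1S)-2,6,6-trimethylcyclohex-2-en-1-yl]penta-2,4-dien-1-ol
Product: 21 triphenyl{(2E,4E)-3-methyl-5-[(1S)-2,6,6-trimethylcyclohex-2-en-1-yl]penta-2,4-dien-1-yl}phosphonium bromide
Conditions: PPh3·HBr, MeOH, rt
Reagents that add atoms: triphenylphosphine hydrobromide, [Br-].c1ccc(cc1)[PH+](c1ccccc1)c1ccccc1
Why: Acid ionisation of the dienylic alcohol and capture of the pentadienyl cation by triphenylphosphine at its unhindered terminus is the standard formation of C15 Wittig salts of ionylidene type.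

Step 12
Reactants: 21 triphenyl{(2E,4E)-3-methyl-5-[(1S)-2,6,6-trimethylcyclohex-2-en-1-yl]penta-2,4-dien-1-yl}phosphonium bromide; 22 (2E,4E,6E)-2,7-dimethylocta-2,4,6-trienedial
Product: 24 (2E,4E,6E,8E,10E,12E)-2,7,11-trimethyl-13-[(1S)-2,6,6-trimethylcyclohex-2-en-1-yl]trideca-2,4,6,8,10,12-hexaenal, via phosphonium ylide 23 (not isolated)
Conditions: 22 (3 equiv), NaOMe, CH2Cl2/MeOH, −10 °C to rt; then I2 (cat.), hexane, rt
Reagents that add atoms: none
Why: Wittig olefination of the semistabilised ylide forms C11=C12, the excess of dialdehyde should hold the reaction at mono-olefination, and iodine-catalysed equilibration should take the new bond to E.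

Step 13
Reactants: 24 (2E,4E,6E,8E,10E,12E)-2,7,11-trimethyl-13-[(1S)-2,6,6-trimethylcyclohex-2-en-1-yl]trideca-2,4,6,8,10,12-hexaenal
Product: 25 (2E,4E,6E,8E,10E,12E)-2,7,11-trimethyl-13-[(1S)-2,6,6-trimethylcyclohex-2-en-1-yl]trideca-2,4,6,8,10,12-hexaen-1-ol
Conditions: NaBH4, MeOH/THF, 0 °C
Reagents that add atoms: none
Why: Borohydride 1,2-reduction of the polyenal gives the allylic alcohol needed for the second Wittig salt.

Step 14
Reactants: 25 (2E,4E,6E,8E,10E,12E)-2,7,11-trimethyl-13-[(1S)-2,6,6-trimethylcyclohex-2-en-1-yl]trideca-2,4,6,8,10,12-hexaen-1-ol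
Product: 26 triphenyl{(2E,4E,6E,8E,10E,12E)-2,7,11-trimethyl-13-[(1S)-2,6,6-trimethylcyclohex-2-en-1-yl]trideca-2,4,6,8,10,12-hexaen-1-yl}phosphonium bromide
Conditions: PPh3·HBr, MeOH/CH2Cl2, 0 °C to rt
Reagents that add atoms: triphenylphosphine hydrobromide, [Br-].c1ccc(cc1)[PH+](c1ccccc1)c1ccccc1
Why: The same acid-mediated phosphonium salt formation applies to the C25 polyenyl alcohol, whose ring carries no acid-labile group.

Step 15
Reactants: 17 (2E,4E)-3-methyl-5-[(1S)-2,6,6-trimethylcyclohex-2-en-1-yl]penta-2,4-dienenitrile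
Product: 27 (2E,4E)-3-methyl-5-[(1S)-2,6,6-trimethyl-4-oxocyclohex-2-en-1-yl]penta-2,4-dienenitrile
Conditions: t-BuOOH (70 % aq), Rh2(cap)4 (1 mol %), 1,2-dichloroethane, 40 °C
Reagents that add atoms: tert-butyl hydroperoxide, CC(C)(C)OO
Why: Peroxyl-radical allylic oxidation should attack the only unhindered ring methylene (C3), as known for α-ionone and its ylidene nitrile, and the base-free medium protects the now vinylogously acidic C6–H.

Step 16
Reactants: 27 (2E,4E)-3-methyl-5-[(1S)-2,6,6-trimethyl-4-oxocyclohex-2-en-1-yl]penta-2,4-dienenitrile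
Product: 28 (2E,4E)-5-[(1S,4S)-4-hydroxy-2,6,6-trimethylcyclohex-2-en-1-yl]-3-methylpenta-2,4-dienenitrile
Conditions: L-Selectride, THF, −78 °C; then H2O
Reagents that add atoms: none
Why: 1,2-Reduction of the β,β-disubstituted enone by a bulky hydride, which should avoid the face screened by the axial C1 methyl group (the C6 side chain sits pseudo-axial on the other face) and so place the new hydroxyl trans to the side chain, giving (4S) by substrate control.

Step 17
Reactants: 28 (2E,4E)-5-[(1S,4S)-4-hydroxy-2,6,6-trimethylcyclohex-2-en-1-yl]-3-methylpenta-2,4-dienenitrile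
Product: 30 (2E,4E)-5-[(1S,4S)-4-hydroxy-2,6,6-trimethylcyclohex-2-en-1-yl]-3-methylpenta-2,4-dienal, via bis-aluminated aldimine 29 (not isolated)
Conditions: DIBAL-H (2.5 equiv), CH2Cl2, −78 °C; then aq Rochelle salt
Reagents that add atoms: water, O
Why: DIBAL-H reduction of the nitrile (one equivalent is used up by the free hydroxyl) and mild non-acidic hydrolysis give the hydroxy-aldehyde without ionising the allylic alcohol.

Step 18
Reactants: 26 triphenyl{(2E,4E,6E,8E,10E,12E)-2,7,11-trimethyl-13-[(1S)-2,6,6-trimethylcyclohex-2-en-1-yl]trideca-2,4,6,8,10,12-hexaen-1-yl}phosphonium bromide; 30 (2E,4E)-5-[(1S,4S)-4-hydroxy-2,6,6-trimethylcyclohex-2-en-1-yl]-3-methylpenta-2,4-dienal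
Product: 32 (all-E)-(3S,6S,6'S)-ε,ε-caroten-3-ol, via phosphonium ylide 31 (not isolated)
Conditions: NaOMe, CH2Cl2/MeOH, 0 °C to rt; then reflux in ethyl acetate (Z to E equilibration), crystallisation
Reagents that add atoms: none
Why: Wittig olefination of the C25 ylide with the unprotected C15 hydroxy-aldehyde forms C11'=C12', the mild base should leave both C6 centres and the allylic alcohol intact, and thermal equilibration should give the all-E polyene.

**Compound list**

1 | 2-methylpropanoyl chloride | CC(C)C(=O)Cl | starting material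
2 | 1-ethoxyprop-1-yne | CCOC#CC | starting material
3 | dimethylketene | CC(C)=C=O | intermediate
4 | 3-ethoxy-2,4,4-trimethylcyclobut-2-en-1-one | CCOC1=C(C)C(=O)C1(C)C | intermediate
5 | 3-ethoxy-2,4,4-trimethylcyclobut-2-en-1-ol (racemic, formed as its aluminium alkoxide) | CCOC1=C(C)C(O)C1(C)C | intermediate
6 | 2,4,4-trimethylcyclobut-2-en-1-one | CC1=CC(C)(C)C1=O | intermediate
7 | ethene | C=C | starting material
8 | 2,4,4-trimethylcyclohex-2-en-1-one | CC1=CC(C)(C)CCC1=O | intermediate
9 | (1R)-2,4,4-trimethylcyclohex-2-en-1-ol | O[C@@H]1CCC(C)(C)C=C1C | intermediate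
10 | tributyl(iodomethyl)stannane | CCCC[Sn](CCCC)(CCCC)CI | starting material
11 | tributyl({[(1R)-2,4,4-trimethylcyclohex-2-en-1-yl]oxy}methyl)stannane | CCCC[Sn](CCCC)(CCCC)CO[C@@H]1CCC(C)(C)C=C1C | intermediate
12 | ({[(1R)-2,4,4-trimethylcyclohex-2-en-1-yl]oxy}methyl)lithium | [Li]CO[C@@H]1CCC(C)(C)C=C1C | intermediate
13 | [(1S)-2,6,6-trimethylcyclohex-2-en-1-yl]methanol ((S)-α-cyclogeraniol) | CC1=CCCC(C)(C)[C@@H]1CO | intermediate
14 | (1S)-2,6,6-trimethylcyclohex-2-ene-1-carbaldehyde ((S)-α-cyclocitral) | CC1=CCCC(C)(C)[C@@H]1C=O | intermediate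
15 | diethyl [(2E)-3-cyano-2-methylprop-2-en-1-yl]phosphonate | CCOP(=O)(OCC)C/C(C)=C/C#N | starting material
16 | lithium salt of the α-carbanion of 15 | [Li+].CCOP(=O)(OCC)[CH-]/C(C)=C/C#N | intermediate
17 | (2E,4E)-3-methyl-5-[(1S)-2,6,6-trimethylcyclohex-2-en-1-yl]penta-2,4-dienenitrile | CC1=CCCC(C)(C)[C@@H]1/C=C/C(C)=C/C#N | intermediate
18 | N-(diisobutylalumanyl)imine of aldehyde 19 | CC1=CCCC(C)(C)[C@@H]1/C=C/C(C)=C/C=N[Al](CC(C)C)CC(C)C | intermediate
19 | (2E,4E)-3-methyl-5-[(1S)-2,6,6-trimethylcyclohex-2-en-1-yl]penta-2,4-dienal | CC1=CCCC(C)(C)[C@@H]1/C=C/C(C)=C/C=O | intermediate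
20 | (2E,4E)-3-methyl-5-[(1S)-2,6,6-trimethylcyclohex-2-en-1-yl]penta-2,4-dien-1-ol | CC1=CCCC(C)(C)[C@@H]1/C=C/C(C)=C/CO | intermediate
21 | triphenyl{(2E,4E)-3-methyl-5-[(1S)-2,6,6-trimethylcyclohex-2-en-1-yl]penta-2,4-dien-1-yl}phosphonium bromide | CC1=CCCC(C)(C)[C@@H]1/C=C/C(C)=C/C[P+](c2ccccc2)(c3ccccc3)c4ccccc4.[Br-] | intermediate
22 | (2E,4E,6E)-2,7-dimethylocta-2,4,6-trienedial | O=C/C(C)=C/C=C/C=C(C)/C=O | starting material
23 | ylide of 21 | CC1=CCCC(C)(C)[C@@H]1/C=C/C(C)=C/C=P(c2ccccc2)(c3ccccc3)c4ccccc4 | intermediate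
24 | (2E,4E,6E,8E,10E,12E)-2,7,11-trimethyl-13-[(1S)-2,6,6-trimethylcyclohex-2-en-1-yl]trideca-2,4,6,8,10,12-hexaenal | CC1=CCCC(C)(C)[C@@H]1/C=C/C(C)=C/C=C/C(C)=C/C=C/C=C(C)/C=O | intermediate
25 | (2E,4E,6E,8E,10E,12E)-2,7,11-trimethyl-13-[(1S)-2,6,6-trimethylcyclohex-2-en-1-yl]trideca-2,4,6,8,10,12-hexaen-1-ol | CC1=CCCC(C)(C)[C@@H]1/C=C/C(C)=C/C=C/C(C)=C/C=C/C=C(C)/CO | intermediate
26 | triphenyl{(2E,4E,6E,8E,10E,12E)-2,7,11-trimethyl-13-[(1S)-2,6,6-trimethylcyclohex-2-en-1-yl]trideca-2,4,6,8,10,12-hexaen-1-yl}phosphonium bromide | CC1=CCCC(C)(C)[C@@H]1/C=C/C(C)=C/C=C/C(C)=C/C=C/C=C(C)/C[P+](c2ccccc2)(c3ccccc3)c4ccccc4.[Br-] | intermediate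
27 | (2E,4E)-3-methyl-5-[(1S)-2,6,6-trimethyl-4-oxocyclohex-2-en-1-yl]penta-2,4-dienenitrile | CC1=CC(=O)CC(C)(C)[C@@H]1/C=C/C(C)=C/C#N | intermediate
28 | (2E,4E)-5-[(1S,4S)-4-hydroxy-2,6,6-trimethylcyclohex-2-en-1-yl]-3-methylpenta-2,4-dienenitrile | CC1=C[C@@H](O)CC(C)(C)[C@@H]1/C=C/C(C)=C/C#N | intermediate
29 | O,N-bis(diisobutylalumanyl) derivative of the imine of 30 | CC1=C[C@@H](O[Al](CC(C)C)CC(C)C)CC(C)(C)[C@@H]1/C=C/C(C)=C/C=N[Al](CC(C)C)CC(C)C | intermediate
30 | (2E,4E)-5-[(1S,4S)-4-hydroxy-2,6,6-trimethylcyclohex-2-en-1-yl]-3-methylpenta-2,4-dienal | CC1=C[C@@H](O)CC(C)(C)[C@@H]1/C=C/C(C)=C/C=O | intermediate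
31 | ylide of 26 | CC1=CCCC(C)(C)[C@@H]1/C=C/C(C)=C/C=C/C(C)=C/C=C/C=C(C)/C=P(c2ccccc2)(c3ccccc3)c4ccccc4 | intermediate
32 | (all-E)-(3S,6S,6'S)-ε,ε-caroten-3-ol | CC1=CCCC(C)(C)[C@@H]1/C=C/C(C)=C/C=C/C(C)=C/C=C/C=C(C)/C=C/C=C(C)/C=C/[C@@H]1C(C)=C[C@@H](O)CC1(C)C | target
33 | 2-methylpropanal (used only in the fallback for step 3) | CC(C)C=O | starting material
34 | pent-1-en-3-one (used only in the fallback for step 3) | CCC(=O)C=C | starting material

**Step count and risks**

Total step count: 18. Longest linear sequence: 15 steps (steps 1–14 and 18); the right-hand branch runs through steps 1–8, 15–17 and 18.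

Steps most likely to fail:

Step 3 (proposed new method). The rhodacycle formed after ethene insertion may undergo β-hydride elimination to an open-chain vinyl ketone, or lose CO to give a cyclopentene. The cyclobutenone may also open thermally to the vinylketene, which can dimerise or suffer a 1,5-hydrogen shift before ethene is taken up. The fallback gives up the ethene insertion and builds the same ring by a known Robinson-type annulation. It sets out from commercial 2-methylpropanal 33 and pent-1-en-3-one 34 (catalytic H2SO4, toluene, reflux with removal of water). Conjugate addition of the aldehyde enol to the enone gives 2,2-dimethyl-5-oxoheptanal F1, which closes by intramolecular aldol condensation. The fallback comes back to the route at compound 8.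

Step 6. The congested C6 terminus next to the CMe2 group may slow the concerted [2,3] shift, so that the radical-pair [1,2]-Wittig pathway or protonation of the organolithium competes and chirality transfer is eroded. The fallback sets out from compound 9 and uses a different one-carbon [2,3] shift. Heating 9 with N,N-dimethylformamide dimethyl acetal (xylene, 160 °C, sealed vessel) should form the alkoxy(dimethylamino)carbene, which rearranges suprafacially to (1S)-N,N,2,6,6-pentamethylcyclohex-2-ene-1-carboxamide F2. Reduction of F2 with LiEt3BH in THF gives the primary alcohol, and the fallback comes back to the route at compound 13.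

Step 16. Facial selectivity may be poor, because the pseudo-axial side chain at C6 and the axial C1 methyl group screen opposite faces of the ketone, so the cis-alcohol may predominate. The fallback sets out from compound 27 and replaces direct control by an inversion sequence. Luche reduction (NaBH4, CeCl3·7H2O, MeOH, −78 °C), in which the small hydride should attack axially, gives (2E,4E)-5-[(1S,4R)-4-hydroxy-2,6,6-trimethylcyclohex-2-en-1-yl]-3-methylpenta-2,4-dienenitrile F3. Mitsunobu reaction of F3 (4-nitrobenzoic acid, PPh3, DIAD, THF, 0 °C) inverts C3 to give (1S,4S)-4-[(1E,3E)-4-cyano-3-methylbuta-1,3-dien-1-yl]-3,5,5-trimethylcyclohex-2-en-1-yl 4-nitrobenzoate F4. Methanolysis of F4 (K2CO3, MeOH, 0 °C) comes back to the route at compound 28; cis-alcohol formed in the main step can enter the same sequence.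

Further compounds
F1 | step 3 | 2,2-dimethyl-5-oxoheptanal | CCC(=O)CCC(C)(C)C=O
F2 | step 6 | (1S)-N,N,2,6,6-pentamethylcyclohex-2-ene-1-carboxamide | CC1=CCCC(C)(C)[C@@H]1C(=O)N(C)C
F3 | step 16 | (2E,4E)-5-[(1S,4R)-4-hydroxy-2,6,6-trimethylcyclohex-2-en-1-yl]-3-methylpenta-2,4-dienenitrile | CC1=C[C@H](O)CC(C)(C)[C@@H]1/C=C/C(C)=C/C#N
F4 | step 16 | (1S,4S)-4-[(1E,3E)-4-cyano-3-methylbuta-1,3-dien-1-yl]-3,5,5-trimethylcyclohex-2-en-1-yl 4-nitrobenzoate | CC1=C[C@@H](OC(=O)c2ccc(cc2)[N+](=O)[O-])CC(C)(C)[C@@H]1/C=C/C(C)=C/C#N
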